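**Retrosynthetic overview**
1. Target 22 ⇐ MnO2 oxidation of the doubly allylic carbinol 21 ⇐ CrCl2/NiCl2 ring closure (C2–C3) of Z-vinyl iodide/E-enal 20; the ten-membered carbocycle is formed last.
2. α-Methylene lactone of 20 ⇐ butenolide 15 by copper-hydride conjugate reduction (sets C7, cis ring fusion) and Eschenmoser methylenation.
3. 15 ⇐ key step: dearomatising vinylogous Mukaiyama aldol of 2-silyloxyfuran 13 with enal 12 (C8–C9 bond, both carbinol centres).
4. 13 ⇐ butenolide 9 ⇐ singlet-oxygen dearomatisation/NaBH4 of 3-substituted furan 7 ⇐ furan-3-carbaldehyde 1 (asymmetric propargylation sets C6, Z-carboalumination sets C3=C4, tiglate put on early).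
5. Ring order: five-membered lactone (from the furan) first, ten-membered ring second.

Assumption: germacrane locants are used in the text (C2 ketone, C3=C4 Z, C6 tiglate carbinol, C7/C8 lactone fusion with O on C8, C9 free carbinol, C1=C10 E, C11=C13 methylene); (S)-TRIP is taken as the catalyst antipode that gives the 1S alcohol 3.

**Route**

Step 1
Reactants: 1 furan-3-carbaldehyde; 2 allenylboronic acid pinacol ester
Product: 3 (1S)-1-(furan-3-yl)but-3-yn-1-ol
Conditions: (S)-TRIP phosphoric acid (5 mol %), 4 Å MS, toluene, 0 °C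
Reagents that add atoms: none
Why: Chiral phosphoric acid-catalysed propargylation (SE2' addition of the allenylboronate through a six-membered chair organised by the acid) is established for heteroaromatic aldehydes and sets the C6 carbinol centre by catalyst control.

Step 2
Reactants: 3 (1S)-1-(furan-3-yl)but-3-yn-1-ol
Product: 5 (1S,3Z)-1-(furan-3-yl)-4-iodo-3-methylbut-3-en-1-ol, via alkenylalane 4 (not isolated)
Conditions: Me3Al (3 equiv), Cp2ZrCl2 (25 mol %), ClCH2CH2Cl, 23 °C then reflux; N-iodosuccinimide, THF, −30 °C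
Reagents that add atoms: trimethylaluminium C[Al](C)C; N-iodosuccinimide O=C1CCC(=O)N1I
Why: Negishi zirconium-catalysed carboalumination adds methyl and aluminium syn, heating isomerises the alkenylalane to the alkoxide-chelated Z isomer 4, and iodination with retention gives the Z-trisubstituted vinyl iodide (future C3=C4) without touching C6.

Step 3
Reactants: 5 (1S,3Z)-1-(furan-3-yl)-4-iodo-3-methylbut-3-en-1-ol; 6 tigloyl chloride
Product: 7 (1S,3Z)-1-(furan-3-yl)-4-iodo-3-methylbut-3-en-1-yl (2E)-2-methylbut-2-enoate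
Conditions: Et3N, DMAP (cat.), CH2Cl2, 0 °C to rt
Reagents that add atoms: none
Why: DMAP-catalysed acylation of the secondary alcohol installs the C6 tiglate early, so this oxygen never needs a protecting group; the configuration is unchanged.

Step 4
Reactants: 7 (1S,3Z)-1-(furan-3-yl)-4-iodo-3-methylbut-3-en-1-yl (2E)-2-methylbut-2-enoate
Product: 9 (1S,3Z)-4-iodo-3-methyl-1-(5-oxo-2,5-dihydrofuran-3-yl)but-3-en-1-yl (2E)-2-methylbut-2-enoate, via hydroxybutenolide 8 (not isolated)
Conditions: O2, hν, tetraphenylporphyrin (cat.), iPr2NEt, CH2Cl2, −78 °C; then NaBH4, EtOH, 0 °C; 1 M HCl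
Reagents that add atoms: dioxygen O=O
Why: Singlet-oxygen [4+2] dearomatisation of the furan and base-induced Kornblum–DeLaMare opening at the unhindered ring C–H give the β-substituted γ-hydroxybutenolide regioselectively, and NaBH4 reduction of its masked aldehyde followed by relactonisation gives the butenolide, while the electron-poor tiglate and vinyl iodide alkenes are inert.

Step 5
Reactants: 10 propanal; 11 2,2-dimethoxyacetaldehyde
Product: 12 (2E)-4,4-dimethoxy-2-methylbut-2-enal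
Conditions: pyrrolidine (cat.), AcOH (cat.), THF, 40 °C, slow addition of 10
Reagents that add atoms: none
Why: Amine/acid-catalysed crossed aldol condensation (enamine of propanal onto the non-enolisable glyoxal monoacetal, then dehydration) gives the thermodynamically preferred E enal.

Step 6
Reactants: 9 (1S,3Z)-4-iodo-3-methyl-1-(5-oxo-2,5-dihydrofuran-3-yl)but-3-en-1-yl (2E)-2-methylbut-2-enoate; 12 (2E)-4,4-dimethoxy-2-methylbut-2-enal
Product: 15 (1S,3Z)-1-{(2R)-2-[(1S,2E)-1-hydroxy-4,4-dimethoxy-2-methylbut-2-en-1-yl]-5-oxo-2,5-dihydrofuran-3-yl}-4-iodo-3-methylbut-3-en-1-yl (2E)-2-methylbut-2-enoate, via silyloxyfuran 13 (not isolated), via silyl ether 14 (not isolated)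
Conditions: TMSOTf, Et3N, CH2Cl2, 0 °C; then 12, cinchonidine-derived N-benzylammonium phenoxide (10 mol %, matched pseudo-enantiomer), THF, −78 °C; citric acid, MeOH, 0 °C
Reagents that add atoms: none
Why: Key dearomatising vinylogous Mukaiyama aldol reaction: the aromatic 2-silyloxyfuran, activated by the Lewis-basic phenoxide, attacks the aldehyde through C5 in an open transition state that favours the erythro C8/C9 pair, and the chiral cation (matched with the weak bias of the exocyclic C6 centre, approach anti to its CH2 branch) fixes C8 as R and C9 as S, the non-acidic conditions leaving acetal, tiglate and vinyl iodide intact.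

Step 7
Reactants: 15 (1S,3Z)-1-{(2R)-2-[(1S,2E)-1-hydroxy-4,4-dimethoxy-2-methylbut-2-en-1-yl]-5-oxo-2,5-dihydrofuran-3-yl}-4-iodo-3-methylbut-3-en-1-yl (2E)-2-methylbut-2-enoate
Product: 16 (1S,3Z)-1-{(2R,3R)-2-[(1S,2E)-1-hydroxy-4,4-dimethoxy-2-methylbut-2-en-1-yl]-5-oxooxolan-3-yl}-4-iodo-3-methylbut-3-en-1-yl (2E)-2-methylbut-2-enoate
Conditions: [(Ph3P)CuH]6 (5 mol %), PhMe2SiH, t-BuOH, toluene, rt
Reagents that add atoms: none
Why: Copper-hydride conjugate reduction of the butenolide (much more reactive than the α-substituted acyclic tiglate) delivers hydride to C7 anti to the C8 side chain, which places the C6 and C9 branches cis on the lactone (C7 R).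

Step 8
Reactants: 16 (1S,3Z)-1-{(2R,3R)-2-[(1S,2E)-1-hydroxy-4,4-dimethoxy-2-methylbut-2-en-1-yl]-5-oxooxolan-3-yl}-4-iodo-3-methylbut-3-en-1-yl (2E)-2-methylbut-2-enoate
Product: 19 (1S,3Z)-1-{(2R,3R)-2-[(1S,2E)-1-hydroxy-4,4-dimethoxy-2-methylbut-2-en-1-yl]-4-methylidene-5-oxooxolan-3-yl}-4-iodo-3-methylbut-3-en-1-yl (2E)-2-methylbut-2-enoate, via Mannich base 17 (not isolated), via ammonium iodide 18 (not isolated)
Conditions: LiN(SiMe3)2 (2.3 equiv), THF, −78 °C; CH2=NMe2+ I−, −78 to 0 °C; then MeI, MeOH, rt; aq. NaHCO3, CH2Cl2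
Reagents that add atoms: N,N-dimethylmethyleneiminium iodide (Eschenmoser's salt) C=[N+](C)C.[I-]
Why: Lactone-enolate Mannich reaction with Eschenmoser's salt, N-methylation and Hofmann-type elimination is the standard α-methylenation; C11 becomes sp2, so no stereocentre is created, and C7/C8 are not enolisable.

Step 9
Reactants: 19 (1S,3Z)-1-{(2R,3R)-2-[(1S,2E)-1-hydroxy-4,4-dimethoxy-2-methylbut-2-en-1-yl]-4-methylidene-5-oxooxolan-3-yl}-4-iodo-3-methylbut-3-en-1-yl (2E)-2-methylbut-2-enoate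
Product: 20 (1S,3Z)-1-{(2R,3R)-2-[(1S,2E)-1-hydroxy-2-methyl-4-oxobut-2-en-1-yl]-4-methylidene-5-oxooxolan-3-yl}-4-iodo-3-methylbut-3-en-1-yl (2E)-2-methylbut-2-enoate
Conditions: Amberlyst-15, acetone/H2O, 0 °C
Reagents that add atoms: water O
Why: Mild acid hydrolysis of the allylic dimethyl acetal liberates the E enal without affecting the lactone, the tiglate or the vinyl iodide.

Step 10
Reactants: 20 (1S,3Z)-1-{(2R,3R)-2-[(1S,2E)-1-hydroxy-2-methyl-4-oxobut-2-en-1-yl]-4-methylidene-5-oxooxolan-3-yl}-4-iodo-3-methylbut-3-en-1-yl (2E)-2-methylbut-2-enoate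
Product: 21 (3aR,4S,6Z,9E,11S,11aR)-8,11-dihydroxy-6,10-dimethyl-3-methylidene-2-oxo-2,3,3a,4,5,8,11,11a-octahydrocyclodeca[b]furan-4-yl (2E)-2-methylbut-2-enoate (both epimers at the new carbinol)
Conditions: CrCl2 (10 equiv), NiCl2 (2 mol %), DMSO/THF, rt, 2 mM, slow addition
Reagents that add atoms: none
Why: Nozaki–Hiyama–Kishi macrocyclisation (nickel-catalysed activation of the vinyl iodide, transmetallation to chromium, 1,2-addition to the enal) closes the ten-membered ring with retention of both alkene geometries and tolerates the free hydroxyl, the esters and the α-methylene lactone; the new C2 carbinol is an inconsequential epimer mixture.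

Step 11
Reactants: 21 (3aR,4S,6Z,9E,11S,11aR)-8,11-dihydroxy-6,10-dimethyl-3-methylidene-2-oxo-2,3,3a,4,5,8,11,11a-octahydrocyclodeca[b]furan-4-yl (2E)-2-methylbut-2-enoate
Product: 22 (3aR,4S,6Z,9E,11S,11aR)-11-hydroxy-6,10-dimethyl-3-methylidene-2,8-dioxo-2,3,3a,4,5,8,11,11a-octahydrocyclodeca[b]furan-4-yl (2E)-2-methylbut-2-enoate
Conditions: MnO2 (15 equiv), CH2Cl2, rt, monitored
Reagents that add atoms: none
Why: Allylic oxidation with MnO2 takes the doubly allylic C2 carbinol much faster than the C9 allylic alcohol, which is deactivated inductively by the C8 oxygen and becomes part of an electron-poor γ-hydroxy enone once C2 is oxidised, giving the cross-conjugated dienone with all stereocentres untouched.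

**Compound list**
1 | furan-3-carbaldehyde | O=Cc1ccoc1 | starting material
2 | allenylboronic acid pinacol ester | C=C=CB1OC(C)(C)C(C)(C)O1 | starting material
3 | (1S)-1-(furan-3-yl)but-3-yn-1-ol | c1occc1[C@@H](O)CC#C | intermediate
4 | dimethylaluminium (1S,3Z)-4-(dimethylalumanyl)-1-(furan-3-yl)-3-methylbut-3-en-1-olate (alkenylalane, not isolated) | c1occc1[C@@H](O[Al](C)C)C/C(C)=C\[Al](C)C | intermediate
5 | (1S,3Z)-1-(furan-3-yl)-4-iodo-3-methylbut-3-en-1-ol | c1occc1[C@@H](O)C/C(C)=C\I | intermediate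
6 | tigloyl chloride, (2E)-2-methylbut-2-enoyl chloride | ClC(=O)/C(C)=C/C | starting material
7 | (1S,3Z)-1-(furan-3-yl)-4-iodo-3-methylbut-3-en-1-yl (2E)-2-methylbut-2-enoate | c1occc1[C@@H](OC(=O)/C(C)=C/C)C/C(C)=C\I | intermediate
8 | (1S,3Z)-1-(2-hydroxy-5-oxo-2,5-dihydrofuran-3-yl)-4-iodo-3-methylbut-3-en-1-yl (2E)-2-methylbut-2-enoate (lactol epimers, not isolated) | OC1OC(=O)C=C1[C@@H](OC(=O)/C(C)=C/C)C/C(C)=C\I | intermediate
9 | (1S,3Z)-4-iodo-3-methyl-1-(5-oxo-2,5-dihydrofuran-3-yl)but-3-en-1-yl (2E)-2-methylbut-2-enoate | C1OC(=O)C=C1[C@@H](OC(=O)/C(C)=C/C)C/C(C)=C\I | intermediate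
10 | propanal | CCC=O | starting material
11 | 2,2-dimethoxyacetaldehyde | COC(OC)C=O | starting material
12 | (2E)-4,4-dimethoxy-2-methylbut-2-enal | O=C/C(C)=C/C(OC)OC | intermediate
13 | (1S,3Z)-4-iodo-3-methyl-1-[5-(trimethylsilyloxy)furan-3-yl]but-3-en-1-yl (2E)-2-methylbut-2-enoate (not isolated) | c1oc(O[Si](C)(C)C)cc1[C@@H](OC(=O)/C(C)=C/C)C/C(C)=C\I | intermediate
14 | O-trimethylsilyl ether of 15 at the new carbinol (not isolated) | O=C1O[C@@H]([C@@H](O[Si](C)(C)C)/C(C)=C/C(OC)OC)C(=C1)[C@@H](OC(=O)/C(C)=C/C)C/C(C)=C\I | intermediate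
15 | (1S,3Z)-1-{(2R)-2-[(1S,2E)-1-hydroxy-4,4-dimethoxy-2-methylbut-2-en-1-yl]-5-oxo-2,5-dihydrofuran-3-yl}-4-iodo-3-methylbut-3-en-1-yl (2E)-2-methylbut-2-enoate | O=C1O[C@@H]([C@@H](O)/C(C)=C/C(OC)OC)C(=C1)[C@@H](OC(=O)/C(C)=C/C)C/C(C)=C\I | intermediate
16 | (1S,3Z)-1-{(2R,3R)-2-[(1S,2E)-1-hydroxy-4,4-dimethoxy-2-methylbut-2-en-1-yl]-5-oxooxolan-3-yl}-4-iodo-3-methylbut-3-en-1-yl (2E)-2-methylbut-2-enoate | O=C1O[C@@H]([C@@H](O)/C(C)=C/C(OC)OC)[C@H](C1)[C@@H](OC(=O)/C(C)=C/C)C/C(C)=C\I | intermediate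
17 | 4-[(dimethylamino)methyl] derivative of 16 on the oxolanone ring (epimers at that carbon, not isolated) | O=C1O[C@@H]([C@@H](O)/C(C)=C/C(OC)OC)[C@H](C1CN(C)C)[C@@H](OC(=O)/C(C)=C/C)C/C(C)=C\I | intermediate
18 | N-methyl quaternary ammonium iodide of 17 (not isolated) | O=C1O[C@@H]([C@@H](O)/C(C)=C/C(OC)OC)[C@H](C1C[N+](C)(C)C)[C@@H](OC(=O)/C(C)=C/C)C/C(C)=C\I.[I-] | intermediate
19 | (1S,3Z)-1-{(2R,3R)-2-[(1S,2E)-1-hydroxy-4,4-dimethoxy-2-methylbut-2-en-1-yl]-4-methylidene-5-oxooxolan-3-yl}-4-iodo-3-methylbut-3-en-1-yl (2E)-2-methylbut-2-enoate | C=C1C(=O)O[C@@H]([C@@H](O)/C(C)=C/C(OC)OC)[C@H]1[C@@H](OC(=O)/C(C)=C/C)C/C(C)=C\I | intermediate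
20 | (1S,3Z)-1-{(2R,3R)-2-[(1S,2E)-1-hydroxy-2-methyl-4-oxobut-2-en-1-yl]-4-methylidene-5-oxooxolan-3-yl}-4-iodo-3-methylbut-3-en-1-yl (2E)-2-methylbut-2-enoate | C=C1C(=O)O[C@@H]([C@@H](O)/C(C)=C/C=O)[C@H]1[C@@H](OC(=O)/C(C)=C/C)C/C(C)=C\I | intermediate
21 | (3aR,4S,6Z,9E,11S,11aR)-8,11-dihydroxy-6,10-dimethyl-3-methylidene-2-oxo-2,3,3a,4,5,8,11,11a-octahydrocyclodeca[b]furan-4-yl (2E)-2-methylbut-2-enoate (both epimers at the ring carbinol next to the two alkenes) | C=C1C(=O)O[C@@H]2[C@H]1[C@@H](OC(=O)/C(C)=C/C)C/C(C)=C\C(O)/C=C(\C)[C@@H]2O | intermediate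
22 | (3aR,4S,6Z,9E,11S,11aR)-11-hydroxy-6,10-dimethyl-3-methylidene-2,8-dioxo-2,3,3a,4,5,8,11,11a-octahydrocyclodeca[b]furan-4-yl (2E)-2-methylbut-2-enoate (CNP0230565.2) | C=C1C(=O)O[C@@H]2[C@H]1[C@@H](OC(=O)/C(C)=C/C)C/C(C)=C\C(=O)/C=C(\C)[C@@H]2O | target

**Step count**
Total: 11 steps. Longest linear sequence: 10 steps (1–4 and 6–11 from furan-3-carbaldehyde); step 5 is a one-step side branch.

**Steps most likely to fail, with fallbacks**

Step 10 (ten-membered ring closure by chromium/nickel coupling; ring strain and oligomerisation). The fallback sets out from 20 and comes back at 22, forming the same C2–C3 bond directly at the ketone level. Pinnick oxidation (NaClO2, NaH2PO4, 2-methylbut-2-ene) turns the aldehyde into the E-enoic acid F3. EtSH/DCC gives the S-ethyl thioester F4. (Me3Sn)2 with Pd(PPh3)4 exchanges iodine for tin to give the Z-vinylstannane F5. An intramolecular Liebeskind–Srogl coupling (Pd2(dba)3, tri(2-furyl)phosphine, CuO2C(C4H3S), THF, high dilution) then closes the ring as the dienone 22, so steps 10 and 11 are both replaced.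

Step 6 (two new stereocentres set next to a weakly biasing centre; risk of low erythro/threo or facial selectivity). The fallback sets out from 9 and comes back at 15, replacing C–C-bond stereocontrol by redox stereocontrol. 9 is silylated to 13 as before and combined with 12 using stoichiometric Bu4N+ Ph3SiF2− and no chiral catalyst, giving the C8/C9-stereorandom aldol adduct F1. Dess–Martin oxidation gives the 5-acylbutenolide F2, in which the C8 hydrogen (γ to the lactone carbonyl, α to the ketone) epimerises freely. Transfer hydrogenation with RuCl(p-cymene)[TsDPEN] (the enantiomer that gives the 9S carbinol) in HCO2H/Et3N then reduces the ketone under dynamic kinetic resolution (reagent control at C9, anti Felkin relationship to the C8 oxygen), converging on 15.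

Step 11 (chemoselective oxidation of one of two allylic alcohols; risk of oxidation at C9 or over-oxidation). The fallback sets out from 20 and comes back at 22 with C9 protected. TBSOTf/2,6-lutidine gives the C9 silyl ether F6. The same CrCl2/NiCl2 cyclisation gives the macrocyclic carbinol F7, which has a single free hydroxyl. Dess–Martin periodinane gives the dienone silyl ether F8, and HF·pyridine removes the silyl group to give 22.

Further compounds
F1 | step 6 | aldol adduct 15 as a mixture of stereoisomers at the lactone C2 and the side-chain carbinol | O=C1OC(C(O)/C(C)=C/C(OC)OC)C(=C1)[C@@H](OC(=O)/C(C)=C/C)C/C(C)=C\I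
F2 | step 6 | (1S,3Z)-1-{2-[(2E)-4,4-dimethoxy-2-methylbut-2-enoyl]-5-oxo-2,5-dihydrofuran-3-yl}-4-iodo-3-methylbut-3-en-1-yl (2E)-2-methylbut-2-enoate (ring C2 epimers interconvert) | O=C1OC(C(=O)/C(C)=C/C(OC)OC)C(=C1)[C@@H](OC(=O)/C(C)=C/C)C/C(C)=C\I
F3 | step 10 | carboxylic acid from 20 (CHO oxidised to CO2H, E alkene kept) | C=C1C(=O)O[C@@H]([C@@H](O)/C(C)=C/C(=O)O)[C@H]1[C@@H](OC(=O)/C(C)=C/C)C/C(C)=C\I
F4 | step 10 | S-ethyl thioester of F3 | C=C1C(=O)O[C@@H]([C@@H](O)/C(C)=C/C(=O)SCC)[C@H]1[C@@H](OC(=O)/C(C)=C/C)C/C(C)=C\I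
F5 | step 10 | Z-vinyl(trimethyl)stannane from F4 (iodine replaced by SnMe3) | C=C1C(=O)O[C@@H]([C@@H](O)/C(C)=C/C(=O)SCC)[C@H]1[C@@H](OC(=O)/C(C)=C/C)C/C(C)=C\[Sn](C)(C)C
F6 | step 11 | tert-butyldimethylsilyl ether of 20 at the side-chain carbinol | C=C1C(=O)O[C@@H]([C@@H](O[Si](C)(C)C(C)(C)C)/C(C)=C/C=O)[C@H]1[C@@H](OC(=O)/C(C)=C/C)C/C(C)=C\I
F7 | step 11 | 11-O-tert-butyldimethylsilyl ether of 21 (both epimers at the free carbinol) | C=C1C(=O)O[C@@H]2[C@H]1[C@@H](OC(=O)/C(C)=C/C)C/C(C)=C\C(O)/C=C(\C)[C@@H]2O[Si](C)(C)C(C)(C)C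
F8 | step 11 | 11-O-tert-butyldimethylsilyl ether of 22 | C=C1C(=O)O[C@@H]2[C@H]1[C@@H](OC(=O)/C(C)=C/C)C/C(C)=C\C(=O)/C=C(\C)[C@@H]2O[Si](C)(C)C(C)(C)C
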